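**Assumptions.** (a) Only substrates, intermediates and the ylide are numbered. Simple reagents and catalysts are given by name and SMILES where they leave atoms in the product. (b) The (R)-diarylprolinol silyl ether is assumed to give the (2R,3S)-trans-epoxy aldehyde; use the antipode if the opposite epoxide results. (c) Methylation at C4 is assumed to occur from the α face, because the β face is blocked by the axial C20 methyl. This puts the new methyl equatorial (C18, α) and the ester axial (C19, β).

## Retrosynthetic overview
1. Target (17) comes from hydrolysis of methyl ester 16. The C4 quaternary centre (axial CO2Me, equatorial Me) comes from α-face methylation of the β-keto ester 12. The C3 oxygen is excised afterwards by Barton–McCombie deoxygenation.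
2. β-Hydroxy ester 11 comes from a proposed Ti(III)-catalysed radical polyene cascade of the (3S)-glycidic ester 10. Ring A (C4–C5) forms first, then ring B (C9–C10), in one operation. The cascade also sets C5, C9 and C10 and ends in the exocyclic C8=C17 alkene.
3. Glycidate 10 comes from an organocatalytic epoxidation of enal 7, which is made by a Wittig reaction on aldehyde 5. Aldehyde 5 comes from terminal-selective epoxidation and periodate cleavage of geranylgeranyl acetate (2), which is made from commercial geranylgeraniol (1).

## Route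

**Step 1**
Reactants: 1, (2E,6E,10E)-geranylgeraniol
Product: 2, geranylgeranyl acetate
Conditions: Ac2O, pyridine, DMAP (cat.), CH2Cl2, 0 °C → rt
Reagents that add atoms: acetic anhydride, CC(=O)OC(C)=O
Why: Standard O-acetylation of a primary allylic alcohol; it installs the C15 acetate that is carried through to the target.

**Step 2**
Reactants: 2
Product: 3, terminal bromohydrin (14-bromo-15-hydroxy-14,15-dihydrogeranylgeranyl acetate, racemic at C14)
Conditions: NBS (1.05 equiv), THF/H2O, 0 °C
Reagents that add atoms: N-bromosuccinimide, O=C1CCC(=O)N1Br; water, O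
Why: Halohydrin formation is Markovnikov (OH goes to the tertiary carbon). It is selective for the terminal trisubstituted alkene, which is the most accessible, so 3 is the main mono-adduct (expected yield about 35–45%).

**Step 3**
Reactants: 3
Product: 4, 14,15-epoxygeranylgeranyl acetate (racemic)
Conditions: K2CO3 (1.2 equiv), MeOH, 0 °C, 45 min
Reagents that add atoms: none
Why: Intramolecular SN2 closure of the bromohydrin alkoxide (Williamson). The stereocentre is destroyed in the next step, so racemic material is fine. The cold, short reaction time is meant to leave the acetate intact.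

**Step 4**
Reactants: 4
Product: 5, (4E,8E,12E)-14-acetoxy-4,8,12-trimethyltetradeca-4,8,12-trienal
Conditions: H5IO6, Et2O/THF, 0 °C → rt
Reagents that add atoms: none
Why: Acid-mediated epoxide hydration followed by Malaprade cleavage of the diol (acetone is lost). This gives the C3 aldehyde and truncates the terminal gem-dimethyl unit.

**Step 5**
Reactants: 5; 6, (triphenylphosphoranylidene)acetaldehyde
Product: 7, (2E,6E,10E,14E)-16-acetoxy-6,10,14-trimethylhexadeca-2,6,10,14-tetraenal
Conditions: toluene, 80 °C
Reagents that add atoms: 6 itself supplies the two carbons (O=CC=P(c1ccccc1)(c1ccccc1)c1ccccc1)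
Why: Wittig olefination with a stabilised ylide gives the E-enal selectively. This adds C4 and C19.

**Step 6**
Reactants: 7
Product: 8, (2R,3S)-trans-epoxy aldehyde, O=C[C@@H]1O[C@H]1CC/C(C)=C/…
Conditions: 30% aq. H2O2, (R)-diarylprolinol TMS-ether catalyst (10 mol %), CH2Cl2, rt
Reagents that add atoms: hydrogen peroxide, OO
Why: Jørgensen iminium-activated nucleophilic epoxidation acts only on the enal, so the isolated alkenes are untouched. Catalyst chirality sets C3 (3S) and C4 (trans). C3 later relays absolute stereochemistry into the cascade and is then excised.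

**Step 7**
Reactants: 8
Product: 9, (2R,3S)-epoxy acid
Conditions: NaClO2, NaH2PO4, 2-methyl-2-butene, tBuOH/H2O, 0 °C
Reagents that add atoms: sodium chlorite, [O-]Cl=O
Why: Pinnick oxidation; the alkene scavenger traps HOCl so the polyene survives.

**Step 8**
Reactants: 9
Product: 10, methyl (2R,3S)-glycidate, COC(=O)[C@@H]1O[C@H]1CC/C(C)=C/CC/C(C)=C/CC/C(C)=C/COC(C)=O
Conditions: TMSCHN2, MeOH/PhMe, 0 °C
Reagents that add atoms: trimethylsilyldiazomethane, C[Si](C)(C)C=[N+]=[N-]
Why: Mild methyl esterification of a sensitive epoxy acid that leaves the acetate and epoxide intact.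

**Step 9**
Reactants: 10
Product: 11, 3β-hydroxy-4α-(methoxycarbonyl)-18-norlabda-8(17),13E-dien-15-yl acetate, C=C1CC[C@@H]2[C@](C)(CC[C@H](O)[C@H]2C(=O)OC)[C@H]1CC/C(C)=C/COC(C)=O
Conditions: Cp2TiCl2 (20 mol %), Mn dust, 2,4,6-collidine, TMSCl, THF, rt; then 1 M aq. HCl/THF to remove the O-TMS group
Reagents that add atoms: none (TMSCl only silylates transiently)
Why: Proposed new method: Cp2TiCl opens the glycidic ester at the C–O bond α to the ester, giving a Ti(IV) alkoxide at C3 (ester-chelated) and an electrophilic secondary α-ester radical at C4. That radical adds 6-endo to the electron-rich C5=C10 alkene (polarity matched, Markovnikov). The tertiary C10 radical then adds 6-endo to C9=C8 through a chair–chair arrangement with the 3-OTi group equatorial. This fixes the trans-decalin and the 5α-H, 10β-Me and 9α-H centres, with the (3S) centre selecting the normal enantiomeric series. The C8 radical is trapped by a second Ti(III) and β-hydride eliminates toward C17 to give the exocyclic alkene. Collidine·HCl, TMSCl and Mn regenerate Cp2TiCl. The closest known reactions are the Cp2TiCl-catalysed radical cascade of terminal epoxypolyprenes and the Ti(III) α-C–O opening of α,β-epoxy carbonyls. The C4 configuration is not controlled here and is erased at step 11.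

**Step 10**
Reactants: 11
Product: 12, β-keto ester (C4 epimerisable, left unspecified), C=C1CC[C@@H]2[C@](C)(CCC(=O)C2C(=O)OC)[C@H]1CC/C(C)=C/COC(C)=O
Conditions: Dess–Martin periodinane, NaHCO3, CH2Cl2, 0 °C → rt
Reagents that add atoms: none
Why: Oxidation of the secondary alcohol to the ketone; buffering protects the exocyclic alkene and the allylic acetate.

**Step 11**
Reactants: 12
Product: 13, C=C1CC[C@@H]2[C@](C)(CCC(=O)[C@]2(C)C(=O)OC)[C@H]1CC/C(C)=C/COC(C)=O
Conditions: MeI, K2CO3, acetone, 50 °C
Reagents that add atoms: methyl iodide, CI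
Why: C-alkylation of the stabilised β-keto ester enolate. Attack from the β face is blocked by the 1,3-diaxial C20 methyl, so methylation occurs from the α face (known for 4-substituted 3-oxo-5α systems). This gives 4α-Me (C18) and 4β-CO2Me (C19, axial), setting C4 as in the target.

**Step 12**
Reactants: 13
Product: 14, C=C1CC[C@@H]2[C@](C)(CC[C@H](O)[C@]2(C)C(=O)OC)[C@H]1CC/C(C)=C/COC(C)=O
Conditions: NaBH4, MeOH/CH2Cl2 (1:1), 0 °C
Reagents that add atoms: none (hydride only)
Why: Chemoselective reduction of the ketone in the presence of the ester and acetate. The C3 configuration is irrelevant because C3 is deoxygenated next.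

**Step 13**
Reactants: 14
Product: 15, O-phenyl thionocarbonate, C=C1CC[C@@H]2[C@](C)(CC[C@H](OC(=S)Oc3ccccc3)[C@]2(C)C(=O)OC)[C@H]1CC/C(C)=C/COC(C)=O
Conditions: PhOC(S)Cl, pyridine, DMAP, MeCN, rt
Reagents that add atoms: phenyl chlorothionoformate, S=C(Cl)Oc1ccccc1
Why: Acylation of the hindered secondary alcohol to make a Barton–McCombie radical precursor.

**Step 14**
Reactants: 15
Product: 16, methyl ester of the target, C=C1CC[C@@H]2[C@](C)(CCC[C@]2(C)C(=O)OC)[C@H]1CC/C(C)=C/COC(C)=O
Conditions: Bu3SnH, AIBN (cat.), toluene, 110 °C
Reagents that add atoms: none (H only; tin and thionocarbonate are lost)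
Why: Barton–McCombie radical deoxygenation. The C3 radical is simply quenched by H, and the quaternary C4 is untouched and not epimerisable, so the stereochemistry is kept.

**Step 15**
Reactants: 16
Product: 17, 15-acetoxyisocupressic acid
Conditions: Me3SnOH, 1,2-dichloroethane, 80 °C
Reagents that add atoms: trimethyltin hydroxide as the hydroxide source, C[Sn](C)(C)O
Why: Mild, neutral Nicolaou-type cleavage of a hindered neopentyl methyl ester. The acetate, the alkenes and all stereocentres are retained.

## Compound list
1 | (2E,6E,10E)-geranylgeraniol | CC(C)=CCC/C(C)=C/CC/C(C)=C/CC/C(C)=C/CO | starting material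
2 | geranylgeranyl acetate | CC(C)=CCC/C(C)=C/CC/C(C)=C/CC/C(C)=C/COC(C)=O | intermediate
3 | 14-bromo-15-hydroxy-14,15-dihydro-GG acetate (racemic) | CC(C)(O)C(Br)CC/C(C)=C/CC/C(C)=C/CC/C(C)=C/COC(C)=O | intermediate
4 | 14,15-epoxy-GG acetate (racemic) | CC1(C)OC1CC/C(C)=C/CC/C(C)=C/CC/C(C)=C/COC(C)=O | intermediate
5 | (4E,8E,12E)-14-acetoxy-4,8,12-trimethyltetradeca-4,8,12-trienal | O=CCC/C(C)=C/CC/C(C)=C/CC/C(C)=C/COC(C)=O | intermediate
6 | (triphenylphosphoranylidene)acetaldehyde | O=CC=P(c1ccccc1)(c1ccccc1)c1ccccc1 | starting material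
7 | (2E,6E,10E,14E)-16-acetoxy-6,10,14-trimethylhexadeca-2,6,10,14-tetraenal | O=C/C=C/CC/C(C)=C/CC/C(C)=C/CC/C(C)=C/COC(C)=O | intermediate
8 | (2R,3S)-trans-epoxy aldehyde | O=C[C@@H]1O[C@H]1CC/C(C)=C/CC/C(C)=C/CC/C(C)=C/COC(C)=O | intermediate
9 | (2R,3S)-epoxy acid | OC(=O)[C@@H]1O[C@H]1CC/C(C)=C/CC/C(C)=C/CC/C(C)=C/COC(C)=O | intermediate
10 | methyl (2R,3S)-glycidate | COC(=O)[C@@H]1O[C@H]1CC/C(C)=C/CC/C(C)=C/CC/C(C)=C/COC(C)=O | intermediate
11 | 3β-hydroxy-4α-(methoxycarbonyl)-18-norlabda-8(17),13E-dien-15-yl acetate | C=C1CC[C@@H]2[C@](C)(CC[C@H](O)[C@H]2C(=O)OC)[C@H]1CC/C(C)=C/COC(C)=O | intermediate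
12 | 3-oxo β-keto ester (4-H) | C=C1CC[C@@H]2[C@](C)(CCC(=O)C2C(=O)OC)[C@H]1CC/C(C)=C/COC(C)=O | intermediate
13 | 4α-methyl-4β-CO2Me 3-ketone | C=C1CC[C@@H]2[C@](C)(CCC(=O)[C@]2(C)C(=O)OC)[C@H]1CC/C(C)=C/COC(C)=O | intermediate
14 | 3β-alcohol | C=C1CC[C@@H]2[C@](C)(CC[C@H](O)[C@]2(C)C(=O)OC)[C@H]1CC/C(C)=C/COC(C)=O | intermediate
15 | O-phenyl thionocarbonate | C=C1CC[C@@H]2[C@](C)(CC[C@H](OC(=S)Oc3ccccc3)[C@]2(C)C(=O)OC)[C@H]1CC/C(C)=C/COC(C)=O | intermediate
16 | methyl 15-acetoxy-labda-8(17),13E-dien-19-oate | C=C1CC[C@@H]2[C@](C)(CCC[C@]2(C)C(=O)OC)[C@H]1CC/C(C)=C/COC(C)=O | intermediate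
17 | 15-acetoxyisocupressic acid | C=C1CC[C@@H]2[C@](C)(CCC[C@]2(C)C(=O)O)[C@H]1CC/C(C)=C/COC(C)=O | target

## Totals
Total steps: 15. Longest linear sequence: 15, from geranylgeraniol.

## Three steps most likely to fail
1. **Step 9, the proposed Ti(III) cascade.** The α-ester radical may be reduced by Ti(III) to a Ti enolate, giving the acyclic β-hydroxy ester. The C8 radical could also cyclise onto the side-chain alkene to give a tricycle.
   - Fallback (known chemistry): Roskamp homologation of 5 with methyl diazoacetate (SnCl2) gives the acyclic β-keto ester. A Snider Mn(OAc)3/Cu(OAc)2 oxidative radical cascade then gives racemic 12 directly. The enantiomers are resolved by chiral HPLC, or a chiral-auxiliary ester is used, and the route rejoins at step 11.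
2. **Step 11, C4 methylation.** Face selectivity may be imperfect, or O-alkylation or decomposition may compete on the hindered β-keto ester.
   - Fallback: reorder the sequence. Excise the C3 oxygen first by Barton–McCombie on 11, so that C4 becomes a simple 4-H ester. Then methylate the exocyclic ester enolate (LiHMDS, MeI, THF/DMPU, −78 → 0 °C). This requires a C15-OTBS variant prepared by using GG-OTBS instead of the acetate, with TBAF and Ac2O at the end.
3. **Step 15, ester cleavage.** Hydrolysing the axial, neopentyl methyl ester may be slow or may also cleave the allylic acetate.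
   - Fallback: global saponification (KOH, ethylene glycol, 160 °C) gives isocupressic acid. Regioselective re-acetylation of the primary allylic alcohol (Ac2O, pyridine, DMAP cat., 0 °C, aqueous NaHCO3 quench) then gives the target. The hindered acid is not acylated, and any mixed anhydride is hydrolysed on workup.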